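The route cuts the hydroazulene at C1–C5 and C9–C10. The feature exploited is the five-carbon arc C5–C6(O)–C7–C8(CH3)–C9 of the seven-membered ring, next to the quaternary C1 that both rings share. The arc maps onto a 3-oxidopyrylium made from a 4-methylfuran, and C1=C10 onto an isopropenyl group held by the C2–C3–C4 tether. One intramolecular [5+2] cycloaddition then closes the cyclopentane and the oxygen-bridged seven-membered ring and sets C1, C5 and C9. The precursor is an acetoxypyranone from Achmatowicz oxidation of a 4-methyl-2-furyl carbinol. Its side chain carries the valine-derived C4 carbinol (free OH) and a silyl-protected C2 alcohol set by CBS reduction.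

Key step: step 12

Numbering used throughout: C1 = quaternary ring-fusion carbon with CH3; C2 = CH–O (angelate); C3 = CH2; C4 = C(OH)(isopropyl); C5 = ring-fusion CH; C6 = CH–O (4-methoxybenzoate); C7 = CH2; C8 = C(CH3)=; C9 = =CH; C10 = CH2. The five-membered ring is C1–C5; the seven-membered ring is C5–C10 plus C1.

Assumption: s-BuLi/TMEDA deprotonates 3-methylfuran mainly at the α-position remote from the methyl group (C5 of the furan), which gives the 4-methyl-2-furyl nucleophile; any 3-methyl-2-furyl ketone would be removed by chromatography after step 8.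

Remark: 9, 17, 18 and 19 are carried as epimer mixtures at centres that are erased later (C2 in step 5; C5 and C9 in step 12).

Step 1
Reactants: 1 (R)-2-hydroxy-3-methylbutanoic acid; 2 pivalaldehyde
Product: 3 (2R,5R)-2-tert-butyl-5-isopropyl-1,3-dioxolan-4-one (cis)
Conditions: TsOH·H2O (cat.), H2SO4 (cat.), pentane, reflux (Dean–Stark); recrystallisation
Reagents that add atoms: pivalaldehyde, CC(C)(C)C=O
Why: Acid-catalysed acetalisation with water removal gives the thermodynamically preferred cis acetal-lactone, whose tert-butyl-bearing acetal carbon stores the configuration of the future C4.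

Step 2
Reactants: 3 (2R,5R)-2-tert-butyl-5-isopropyl-1,3-dioxolan-4-one; 4 allyl bromide
Product: 6 (2R,5R)-5-allyl-2-tert-butyl-5-isopropyl-1,3-dioxolan-4-one, via lithium enolate 5 (not isolated)
Conditions: LiN(iPr)2, THF, −78 °C; allyl bromide, −78 → −30 °C
Reagents that add atoms: allyl bromide, C=CCBr
Why: Enolate alkylation with self-regeneration of the stereocentre: the planar enolate is allylated anti to the tert-butyl group, so the allyl group takes the place of the original hydrogen and the quaternary C4 forms with retention.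

Step 3
Reactants: 6 (2R,5R)-5-allyl-2-tert-butyl-5-isopropyl-1,3-dioxolan-4-one
Product: 7 2-[(2R,4R)-2-tert-butyl-4-isopropyl-5-oxo-1,3-dioxolan-4-yl]acetaldehyde
Conditions: O3, CH2Cl2, −78 °C; PPh3, −78 → 25 °C
Reagents that add atoms: ozone, [O-][O+]=O
Why: Ozonolysis with reductive work-up cleaves the only alkene to the C2 aldehyde and leaves the acetal-lactone and C4 untouched.

Step 4
Reactants: 7 2-[(2R,4R)-2-tert-butyl-4-isopropyl-5-oxo-1,3-dioxolan-4-yl]acetaldehyde; 8 isopropenylmagnesium bromide
Product: 9 (2R,5R)-2-tert-butyl-5-(2-hydroxy-3-methylbut-3-en-1-yl)-5-isopropyl-1,3-dioxolan-4-one (both C2 epimers)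
Conditions: THF, −78 °C; AcOH/THF quench at −78 °C
Reagents that add atoms: isopropenylmagnesium bromide, CC(=C)[Mg]Br
Why: Grignard addition to the aldehyde, which is far more electrophilic than the hindered dioxolanone carbonyl, brings in C1, C10 and the C1 methyl; C2 is left uncontrolled because the next two steps erase and reset it, and the cold acidic quench keeps the alkoxide from lactonising.

Step 5
Reactants: 9 (2R,5R)-2-tert-butyl-5-(2-hydroxy-3-methylbut-3-en-1-yl)-5-isopropyl-1,3-dioxolan-4-one
Product: 10 (2R,5R)-2-tert-butyl-5-isopropyl-5-(3-methyl-2-oxobut-3-en-1-yl)-1,3-dioxolan-4-one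
Conditions: Dess–Martin periodinane, CH2Cl2, 0 → 25 °C
Reagents that add atoms: none
Why: Dess–Martin oxidation of the allylic alcohol under non-basic conditions gives the α-methylene ketone without β-elimination of the C4 oxygen.

Step 6
Reactants: 10 (2R,5R)-2-tert-butyl-5-isopropyl-5-(3-methyl-2-oxobut-3-en-1-yl)-1,3-dioxolan-4-one
Product: 11 (2R,5R)-2-tert-butyl-5-[(2R)-2-hydroxy-3-methylbut-3-en-1-yl]-5-isopropyl-1,3-dioxolan-4-one
Conditions: (S)-2-methyl-CBS-oxazaborolidine [(S)-1-methyl-3,3-diphenyl-tetrahydro-1H,3H-pyrrolo[1,2-c][1,3,2]oxazaborole] (0.2 equiv), catecholborane, toluene, −78 °C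
Reagents that add atoms: none
Why: Corey–Bakshi–Shibata reduction under catalyst control: with the α-branched isopropenyl group as the large substituent the (S)-catalyst should give the (R)-carbinol at C2, and catecholborane does not hydroborate the alkene.

Step 7
Reactants: 11 (2R,5R)-2-tert-butyl-5-[(2R)-2-hydroxy-3-methylbut-3-en-1-yl]-5-isopropyl-1,3-dioxolan-4-one
Product: 12 (2R,5R)-2-tert-butyl-5-[(2R)-2-(tert-butyldimethylsilyloxy)-3-methylbut-3-en-1-yl]-5-isopropyl-1,3-dioxolan-4-one
Conditions: TBSOTf, 2,6-lutidine, CH2Cl2, −78 °C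
Reagents that add atoms: tert-butyldimethylsilyl triflate, CC(C)(C)[Si](C)(C)OS(=O)(=O)C(F)(F)F
Why: Silylation of the secondary alcohol by the silyl triflate is fast at low temperature and caps the C2 hydroxyl before it can translactonise onto the dioxolanone.

Step 8
Reactants: 12 (2R,5R)-2-tert-butyl-5-[(2R)-2-(tert-butyldimethylsilyloxy)-3-methylbut-3-en-1-yl]-5-isopropyl-1,3-dioxolan-4-one; 13 3-methylfuran
Product: 16 (2R,4R)-4-(tert-butyldimethylsilyloxy)-2-hydroxy-2-isopropyl-5-methyl-1-(4-methylfuran-2-yl)hex-5-en-1-one, via 4-methyl-2-furyllithium 14 (not isolated), via lithium hemiketalate 15 (not isolated)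
Conditions: 3-methylfuran, s-BuLi, TMEDA, THF, −78 → −20 °C; then 12, −78 °C; H2O, 0 → 25 °C
Reagents that add atoms: 3-methylfuran, Cc1ccoc1
Why: α-Lithiation of the furan followed by acyl substitution at the dioxolanone carbonyl: the cyclic lithium hemiketalate resists a second addition and on aqueous work-up collapses to the α-hydroxy ketone with loss of pivalaldehyde, C4 being untouched.

Step 9
Reactants: 16 (2R,4R)-4-(tert-butyldimethylsilyloxy)-2-hydroxy-2-isopropyl-5-methyl-1-(4-methylfuran-2-yl)hex-5-en-1-one
Product: 17 (2R,4R)-4-(tert-butyldimethylsilyloxy)-2-isopropyl-5-methyl-1-(4-methylfuran-2-yl)hex-5-ene-1,2-diol (both C5 epimers)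
Conditions: NaBH4, MeOH, 0 °C
Reagents that add atoms: none
Why: Borohydride reduction of the furyl ketone gives the furfuryl alcohol needed for ring expansion; the new C5 centre needs no control because it becomes sp2 in the ylide.

Step 10
Reactants: 17 (2R,4R)-4-(tert-butyldimethylsilyloxy)-2-isopropyl-5-methyl-1-(4-methylfuran-2-yl)hex-5-ene-1,2-diol
Product: 18 6-hydroxy-5-methyl-2H-pyran-3(6H)-one carrying at its C2 the (3R,5R)-5-(tert-butyldimethylsilyloxy)-3-hydroxy-2,6-dimethylhept-6-en-3-yl chain (epimers at both pyranone sp3 carbons)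
Conditions: NBS, NaHCO3, NaOAc, THF/H2O (4:1), 0 °C
Reagents that add atoms: water, O
Why: Achmatowicz oxidative rearrangement: the electron-rich furan is oxidised much faster than the 1,1-disubstituted alkene, the C5 hydroxyl closes onto C9 to give the pyranone hemiacetal, and the buffer keeps the tertiary C4 hydroxyl from ketalising at C9.

Step 11
Reactants: 18 the 6-hydroxypyranone
Product: 19 6-acetoxy-5-methyl-2H-pyran-3(6H)-one carrying at its C2 the (3R,5R)-5-(tert-butyldimethylsilyloxy)-3-hydroxy-2,6-dimethylhept-6-en-3-yl chain (epimers at both pyranone sp3 carbons)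
Conditions: Ac2O, pyridine, DMAP (cat.), CH2Cl2, 0 °C
Reagents that add atoms: acetic anhydride, CC(=O)OC(C)=O
Why: Acylation of the hemiacetal hydroxyl, far more reactive than the tertiary C4 alcohol, installs the leaving group for ylide formation; both anomers serve.

Step 12
Reactants: 19 the acetoxypyranone
Product: 21 oxygen-bridged (C5–O–C9) hydroazulenone with C6 ketone conjugated to C7=C8(CH3), quaternary C1–CH3, C2–OTBS and C4(OH)(isopropyl), via oxidopyrylium ylide 20 (not isolated)
Conditions: DBU, CH2Cl2 (0.01 M), 25 → 40 °C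
Reagents that add atoms: none
Why: DBU removes the proton at C5 and acetate leaves C9, giving the planar 3-oxidopyrylium 20, whose termini C5 and C9 add suprafacially to C1=C10 in a concerted thermal [5+2] cycloaddition that forms C1–C5 and C9–C10; both pyranone sp3 centres are erased in 20, so the epimer mixture converges. The closest known reaction is the intramolecular oxidopyrylium–alkene cycloaddition of 6-acetoxypyranones that carry the alkene on a three-atom tether at C2 of the pyranone. The cyclopentane (C1–C5) closes in a 5-exo sense by attack of C5 on the internal alkene carbon C1, and the seven-membered carbocycle (C5 to C10 plus C1) closes through C9–C10 as an oxygen-bridged ring that contains both alkene carbons. C5 and C9 are cis through the oxygen bridge; C1 is fixed relative to them because a three-atom tether can only reach the exo position, which puts the C1 methyl endo over the enone; the ylide face, and so the configuration of all three centres relative to C2 and C4, is chosen by the tether conformation in which the C4 hydroxyl lies in the ylide plane hydrogen-bonded to the oxido oxygen while isopropyl and the C2 silyloxy group sit pseudo-equatorial on the forming five-membered ring. The step needs facial selectivity and must outrun ylide dimerisation and capture of C9 by the C4 hydroxyl: the other face would force isopropyl into the ylide plane against the oxido oxygen and the silyloxy group pseudo-axial, high dilution disfavours dimerisation, and the in-plane hydrogen-bonded hydroxyl cannot reach C9.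

Step 13
Reactants: 21 the oxygen-bridged cycloadduct
Product: 22 trans-fused γ-hydroxy enone (C5–H, C6 ketone, C7=C8(CH3), C9–OH, C2–OTBS, C4–OH)
Conditions: SmI2 (2.5 equiv), THF/MeOH, −78 °C
Reagents that add atoms: none
Why: Reductive cleavage of the α-alkoxy ketone by SmI2 expels the bridging oxygen from C5, whose C–O bond lies parallel to the carbonyl π system; C5 should then be protonated on the face the oxygen has just left, where the samarium-bound C9 alkoxide holds methanol, giving the trans ring fusion that also keeps C6 away from the isopropyl group.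

Step 14
Reactants: 22 the γ-hydroxy enone
Product: 23 trans-fused γ-acetoxy enone (C9–OAc)
Conditions: Ac2O, pyridine, DMAP (cat.), CH2Cl2, 0 → 25 °C
Reagents that add atoms: acetic anhydride, CC(=O)OC(C)=O
Why: Acetylation of the secondary allylic C9 alcohol, with the tertiary C4 alcohol inert, turns the C9 oxygen into a leaving group for the vinylogous reduction.

Step 15
Reactants: 23 the γ-acetoxy enone
Product: 24 β,γ-unsaturated ketone (C6 ketone, C7H2, C8(CH3)=C9, C2–OTBS, C4–OH)
Conditions: SmI2 (2.5 equiv), THF/MeOH, −78 °C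
Reagents that add atoms: none
Why: SmI2 reduction of the γ-acetoxy enone expels acetate from C9 to give the C6–C9 dienolate, and kinetic protonation at the α-carbon C7 leaves the alkene at C8=C9 (reductive vinylogous elimination with deconjugative protonation).

Step 16
Reactants: 24 the β,γ-unsaturated ketone
Product: 25 C4,C6-diol (C6–OH cis to H5, C2–OTBS)
Conditions: Me4NBH(OAc)3, AcOH/MeCN (1:1), −30 °C
Reagents that add atoms: none
Why: Evans–Saksena hydroxyl-directed reduction: the C4 hydroxyl, cis to C6 on the five-membered ring, binds boron and delivers hydride to the carbonyl face it can reach, which places the C6 oxygen cis to H5 as in the target, while the weakly acidic medium leaves the β,γ-alkene in place.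

Step 17
Reactants: 25 the C4,C6-diol; 26 4-methoxybenzoyl chloride
Product: 27 C6 4-methoxybenzoate (C2–OTBS, C4–OH)
Conditions: DMAP, Et3N, CH2Cl2, 25 → 40 °C
Reagents that add atoms: 4-methoxybenzoyl chloride, COc1ccc(cc1)C(Cl)=O
Why: DMAP-catalysed acylation takes the only secondary hydroxyl; the tertiary C4 alcohol does not react.

Step 18
Reactants: 27 the C6 4-methoxybenzoate
Product: 28 C2 alcohol (C2–OH, C4–OH, C6 4-methoxybenzoate)
Conditions: HF·pyridine, pyridine, THF, 0 → 25 °C
Reagents that add atoms: none
Why: Fluoride cleavage of the silyl ether under buffered, weakly acidic conditions avoids acyl migration and ester hydrolysis and spares the tertiary alcohol and the alkene.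

Step 19
Reactants: 28 the C2 alcohol; 29 angelic acid
Product: 31 CNP0204191.1, via mixed anhydride 30 (not isolated)
Conditions: angelic acid, 2,4,6-trichlorobenzoyl chloride, Et3N, toluene, 25 °C; then 28, 75 °C
Reagents that add atoms: angelic acid, C/C=C(/C)C(=O)O
Why: Yamaguchi esterification through the 2,4,6-trichlorobenzoyl mixed anhydride, run without a nucleophilic catalyst so that the (Z)-alkene is not isomerised to the tiglate; the shielded aroyl carbonyl directs the C2 hydroxyl to the angeloyl carbonyl.

Compound list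

1 | (R)-2-hydroxy-3-methylbutanoic acid | CC(C)[C@@H](O)C(=O)O | starting material
2 | pivalaldehyde | CC(C)(C)C=O | starting material
3 | (2R,5R)-2-tert-butyl-5-isopropyl-1,3-dioxolan-4-one (cis) | CC(C)[C@H]1O[C@@H](C(C)(C)C)OC1=O | intermediate
4 | allyl bromide | C=CCBr | starting material
5 | lithium enolate of 3, lithium (2R)-2-tert-butyl-5-isopropyl-1,3-dioxol-4-olate | CC(C)C1=C([O-])O[C@H](C(C)(C)C)O1.[Li+] | intermediate (not isolated)
6 | (2R,5R)-5-allyl-2-tert-butyl-5-isopropyl-1,3-dioxolan-4-one | C=CC[C@]1(C(C)C)O[C@@H](C(C)(C)C)OC1=O | intermediate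
7 | 2-[(2R,4R)-2-tert-butyl-4-isopropyl-5-oxo-1,3-dioxolan-4-yl]acetaldehyde | O=CC[C@]1(C(C)C)O[C@@H](C(C)(C)C)OC1=O | intermediate
8 | isopropenylmagnesium bromide | CC(=C)[Mg]Br | starting material
9 | (2R,5R)-2-tert-butyl-5-(2-hydroxy-3-methylbut-3-en-1-yl)-5-isopropyl-1,3-dioxolan-4-one, both C2 epimers | C=C(C)C(O)C[C@]1(C(C)C)O[C@@H](C(C)(C)C)OC1=O | intermediate
10 | (2R,5R)-2-tert-butyl-5-isopropyl-5-(3-methyl-2-oxobut-3-en-1-yl)-1,3-dioxolan-4-one | C=C(C)C(=O)C[C@]1(C(C)C)O[C@@H](C(C)(C)C)OC1=O | intermediate
11 | (2R,5R)-2-tert-butyl-5-[(2R)-2-hydroxy-3-methylbut-3-en-1-yl]-5-isopropyl-1,3-dioxolan-4-one | C=C(C)[C@H](O)C[C@]1(C(C)C)O[C@@H](C(C)(C)C)OC1=O | intermediate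
12 | (2R,5R)-2-tert-butyl-5-[(2R)-2-(tert-butyldimethylsilyloxy)-3-methylbut-3-en-1-yl]-5-isopropyl-1,3-dioxolan-4-one | C=C(C)[C@H](O[Si](C)(C)C(C)(C)C)C[C@]1(C(C)C)O[C@@H](C(C)(C)C)OC1=O | intermediate
13 | 3-methylfuran | Cc1ccoc1 | starting material
14 | 4-methyl-2-furyllithium | [Li]c1cc(C)co1 | intermediate (not isolated)
15 | lithium hemiketalate from addition of 14 to the carbonyl of 12 (hemiketal carbon unassigned) | C=C(C)[C@H](O[Si](C)(C)C(C)(C)C)C[C@]1(C(C)C)O[C@@H](C(C)(C)C)OC1([O-])c1cc(C)co1.[Li+] | intermediate (not isolated)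
16 | (2R,4R)-4-(tert-butyldimethylsilyloxy)-2-hydroxy-2-isopropyl-5-methyl-1-(4-methylfuran-2-yl)hex-5-en-1-one | C=C(C)[C@H](O[Si](C)(C)C(C)(C)C)C[C@@](O)(C(C)C)C(=O)c1cc(C)co1 | intermediate
17 | (2R,4R)-4-(tert-butyldimethylsilyloxy)-2-isopropyl-5-methyl-1-(4-methylfuran-2-yl)hex-5-ene-1,2-diol, both C5 epimers | C=C(C)[C@H](O[Si](C)(C)C(C)(C)C)C[C@@](O)(C(C)C)C(O)c1cc(C)co1 | intermediate
18 | 6-hydroxy-5-methyl-2-[(3R,5R)-5-(tert-butyldimethylsilyloxy)-3-hydroxy-2,6-dimethylhept-6-en-3-yl]-2H-pyran-3(6H)-one, epimers at C5 and C9 | C=C(C)[C@H](O[Si](C)(C)C(C)(C)C)C[C@@](O)(C(C)C)C1OC(O)C(C)=CC1=O | intermediate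
19 | 6-acetoxy-5-methyl-2-[(3R,5R)-5-(tert-butyldimethylsilyloxy)-3-hydroxy-2,6-dimethylhept-6-en-3-yl]-2H-pyran-3(6H)-one, epimers at C5 and C9 (key-step precursor) | C=C(C)[C@H](O[Si](C)(C)C(C)(C)C)C[C@@](O)(C(C)C)C1OC(OC(C)=O)C(C)=CC1=O | intermediate
20 | 3-oxidopyrylium ylide (5-methyl, C2 bearing the C1–C4 tether) | C=C(C)[C@H](O[Si](C)(C)C(C)(C)C)C[C@@](O)(C(C)C)c1[o+]cc(C)cc1[O-] | intermediate (not isolated)
21 | C5–O–C9 bridged hydroazulenone: C6 ketone, C7=C8(CH3), C1–CH3 endo, C2–OTBS, C4(OH)(isopropyl) | CC(C)(C)[Si](C)(C)O[C@@H]1C[C@@](O)(C(C)C)[C@@]23O[C@@H](C[C@]21C)C(C)=CC3=O | intermediate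
22 | trans-fused γ-hydroxy enone: C5–H, C6 ketone, C7=C8(CH3), C9–OH, C2–OTBS, C4–OH | CC(C)(C)[Si](C)(C)O[C@@H]1C[C@@](O)(C(C)C)[C@@H]2C(=O)C=C(C)[C@@H](O)C[C@]21C | intermediate
23 | trans-fused γ-acetoxy enone (C9–OAc) | CC(C)(C)[Si](C)(C)O[C@@H]1C[C@@](O)(C(C)C)[C@@H]2C(=O)C=C(C)[C@@H](OC(C)=O)C[C@]21C | intermediate
24 | β,γ-unsaturated ketone: C6 ketone, C7H2, C8(CH3)=C9, C2–OTBS, C4–OH | CC(C)(C)[Si](C)(C)O[C@@H]1C[C@@](O)(C(C)C)[C@@H]2C(=O)CC(C)=CC[C@]21C | intermediate
25 | C4,C6-diol with C2–OTBS (C6–OH cis to H5) | CC(C)(C)[Si](C)(C)O[C@@H]1C[C@@](O)(C(C)C)[C@@H]2[C@@H](O)CC(C)=CC[C@]21C | intermediate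
26 | 4-methoxybenzoyl chloride | COc1ccc(cc1)C(Cl)=O | starting material
27 | C6 4-methoxybenzoate with C2–OTBS and free C4–OH | CC(C)(C)[Si](C)(C)O[C@@H]1C[C@@](O)(C(C)C)[C@@H]2[C@@H](OC(=O)c3ccc(OC)cc3)CC(C)=CC[C@]21C | intermediate
28 | C6 4-methoxybenzoate with free C2–OH and C4–OH | O[C@@H]1C[C@@](O)(C(C)C)[C@@H]2[C@@H](OC(=O)c3ccc(OC)cc3)CC(C)=CC[C@]21C | intermediate
29 | angelic acid, (Z)-2-methylbut-2-enoic acid | C/C=C(/C)C(=O)O | starting material
30 | angelic 2,4,6-trichlorobenzoic mixed anhydride | C/C=C(/C)C(=O)OC(=O)c1c(Cl)cc(Cl)cc1Cl | intermediate (not isolated)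
31 | CNP0204191.1: trans-fused hydroazulene with C2 angelate, C4 tertiary alcohol and isopropyl, C6 4-methoxybenzoate, C8(CH3)=C9 | C/C=C(/C)C(=O)O[C@@H]1C[C@@](O)(C(C)C)[C@@H]2[C@@H](OC(=O)c3ccc(OC)cc3)CC(C)=CC[C@]21C | target

Total step count: 19. Longest linear sequence: 19 steps (1 to 31).

Steps most likely to fail

Step 12. The ylide may dimerise, or be captured at C9 by the neighbouring C4 hydroxyl, before it reaches the unactivated 1,1-disubstituted alkene; the facial bias could also prove too small. The fallback sets out from 19 and returns at 21. The C4 hydroxyl would first be capped with N,O-bis(trimethylsilyl)acetamide (CH2Cl2, 40 °C) to give the C4-O-trimethylsilyl ether of the acetoxypyranone F1. Ylide formation and cycloaddition (DBU, MeCN, 60 °C) would then be steered only by the size difference between isopropyl and the silyloxy group at C4 and by the pseudo-equatorial C2 silyloxy group, giving the C4-O-trimethylsilyl ether of the cycloadduct F2. Citric acid in MeOH would remove the trimethylsilyl group and rejoin the route at 21.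

Step 13. The proton may be delivered to C5 from the face opposite to the departing oxygen, which would give the cis ring fusion. The fallback sets out from 21 and returns at 23; it sets C5 by equilibration instead of kinetic protonation. The cis-fused γ-hydroxy enone F3 would be acetylated as in step 14 to the cis-fused γ-acetoxy enone F4. It would not be equilibrated as the free γ-hydroxy enone, which base can isomerise to a 1,4-diketone. F4 would then be treated with DBU in toluene at 25 °C, where reversible enolisation toward C5, the only α-hydrogen of the enone, should drain the material into the trans-fused acetate 23, in which C6 lies anti to the isopropyl group.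

Step 19. Acylation of the neopentyl-type C2 hydroxyl may be slow, and under forcing conditions the angeloyl unit may isomerise to the (E)-isomer. The fallback sets out from 28 and returns at 31; it builds the (Z)-alkene on the substrate instead of transferring it. Steglich esterification with 2-[bis(2,2,2-trifluoroethoxy)phosphoryl]propanoic acid (DCC, DMAP, CH2Cl2) would give the C2 phosphonopropanoate F5, which has no alkene to isomerise and so tolerates forcing conditions. Still–Gennari olefination (KN(SiMe3)2, 18-crown-6, THF, −78 °C; acetaldehyde) would then give the (Z)-2-methylbut-2-enoate 31.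

Further compounds

F1 | step 12 | C4-O-trimethylsilyl ether of acetoxypyranone 19 | C=C(C)[C@H](O[Si](C)(C)C(C)(C)C)C[C@@](O[Si](C)(C)C)(C(C)C)C1OC(OC(C)=O)C(C)=CC1=O
F2 | step 12 | C4-O-trimethylsilyl ether of cycloadduct 21 | CC(C)(C)[Si](C)(C)O[C@@H]1C[C@@](O[Si](C)(C)C)(C(C)C)[C@@]23O[C@@H](C[C@]21C)C(C)=CC3=O
F3 | step 13 | cis-fused C5 epimer of γ-hydroxy enone 22 | CC(C)(C)[Si](C)(C)O[C@@H]1C[C@@](O)(C(C)C)[C@H]2C(=O)C=C(C)[C@@H](O)C[C@]21C
F4 | step 13 | cis-fused C5 epimer of γ-acetoxy enone 23 | CC(C)(C)[Si](C)(C)O[C@@H]1C[C@@](O)(C(C)C)[C@H]2C(=O)C=C(C)[C@@H](OC(C)=O)C[C@]21C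
F5 | step 19 | C2 2-[bis(2,2,2-trifluoroethoxy)phosphoryl]propanoate of 28 | CC(C(=O)O[C@@H]1C[C@@](O)(C(C)C)[C@@H]2[C@@H](OC(=O)c3ccc(OC)cc3)CC(C)=CC[C@]21C)P(=O)(OCC(F)(F)F)OCC(F)(F)F
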